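**Plan**
- Retrosynthetic cuts: ring B at O1–C8a and C2–C3 (acetaldehyde leaves), then C8–prenyl, C8–CH2 of the lavandulyl group, C4a–C4 (propanoyl), and last the C6–side-chain bond, which comes from a Pechmann coumarin of 3,5-dimethoxyphenol whose lactone masks both the acid and O7.
- Forward: the lactone ring forms first on aromatic ring A; the arene is then dressed (Br at C8, propanoyl at C4a, lavandulyl in place of Br), the lactone is opened, ring A is dearomatised by C8 prenylation, and ring B closes last, followed by two unmasking steps.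
- Enabling feature: once dearomatised, ring A is a cyclohexa-2,4-dienone, so C8a=C4a is a true vinylogous-ester alkene; with the C4 acyl carbon as its Z silyl enol ether it forms the 1-methoxy-3-silyloxy diene C8a(OMe)=C4a–C4(OSi)=C3H–CH3, which takes up acetaldehyde as O1–C2.
- Stereochemistry: side-chain centre from CuH/bisphosphine 1,4-reduction of the coumarin; lavandulyl centre from (S)-lavandulol; C8 from a Trost-ligand palladium allylation; C2/C3 from a chiral chromium Schiff-base catalyst, the Z enol ether and the endo transition state.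

Key step: step 11

Assumption: the lavandulol enantiomer needed, SMILES C=C(C)[C@H](CC=C(C)C)CO, is (S) by the CIP rules (it becomes the (2R)-lavandulyl group once its CH2 is bound to carbon); it is taken as purchasable in enantioenriched form, otherwise it comes from lipase resolution of the commercial racemate.

Numbering: compounds 3–11 carry coumarin numbering (coumarin C8 = target C8, coumarin C6 = target C4a, coumarin C4 = side-chain carbon, lactone O1 = target O7); from 12 on the target numbering O1, C2, C3, C4, C4a, C5, C6, C7, C8, C8a is used.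

**Step 1**
Reactants: 1 3,5-dimethoxyphenol; 2 ethyl 3-oxohexanoate
Product: 3 5,7-dimethoxy-4-propyl-2H-chromen-2-one
Conditions: conc. H2SO4, 0 °C → rt
Reagents that add atoms: none
Why: Pechmann condensation: acid-promoted transesterification and ring closure ortho to the hydroxyl of the symmetric, strongly activated phenol can give only one coumarin, which already holds the side-chain carbons and masks the acid and the future C7 oxygen as a lactone.

**Step 2**
Reactants: 3 5,7-dimethoxy-4-propyl-2H-chromen-2-one
Product: 4 (4R)-5,7-dimethoxy-4-propyl-3,4-dihydro-2H-chromen-2-one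
Conditions: Cu(OAc)2·H2O (3 mol %), (S)-DTBM-SEGPHOS (3 mol %), (EtO)2MeSiH, t-BuOH, toluene, 0 °C → rt
Reagents that add atoms: none
Why: CuH-catalysed asymmetric conjugate reduction of a coumarin (a β-aryl-β-alkyl enoate of fixed geometry) delivers hydride to one face of C4 under control of the bisphosphine and t-BuOH protonates the copper enolate, the ligand hand being taken as the one that gives 4R (its antipode is used if the sense of induction proves opposite).

**Step 3**
Reactants: 4 (4R)-5,7-dimethoxy-4-propyl-3,4-dihydro-2H-chromen-2-one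
Product: 5 (4R)-8-bromo-5,7-dimethoxy-4-propyl-3,4-dihydro-2H-chromen-2-one
Conditions: NBS (1.0 equiv), MeCN, 0 °C → rt
Reagents that add atoms: N-bromosuccinimide, O=C1CCC(=O)N1Br
Why: Electrophilic aromatic bromination should go to C8, which is para to the 5-methoxy and ortho to the 7-methoxy group and less crowded than C6 between two methoxy groups, the pattern known from 2-bromination of 3,5-dimethoxytoluene-type arenes.

**Step 4**
Reactants: 5 (4R)-8-bromo-5,7-dimethoxy-4-propyl-3,4-dihydro-2H-chromen-2-one; 6 propanoyl chloride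
Product: 7 (4R)-8-bromo-5,7-dimethoxy-6-propanoyl-4-propyl-3,4-dihydro-2H-chromen-2-one
Conditions: TiCl4, CH2Cl2, −10 °C → rt
Reagents that add atoms: none
Why: Friedel–Crafts acylation can only take the last free ring carbon C6, activated by two ortho methoxy groups, while the bromine blocks C8 and is kept as the coupling handle, and lactone and stereocentre are not touched by TiCl4 at low temperature.

**Step 5**
Reactants: 8 (S)-lavandulol [(2S)-5-methyl-2-(prop-1-en-2-yl)hex-4-en-1-ol]
Product: 9 (S)-lavandulyl iodide [(3S)-3-(iodomethyl)-2,6-dimethylhepta-1,5-diene]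
Conditions: PPh3, I2, imidazole, CH2Cl2, 0 °C → rt
Reagents that add atoms: iodine, II
Why: Appel-type iodination replaces the primary hydroxyl by SN2 at CH2, so the adjacent stereocentre and both alkenes are not involved.

**Step 6**
Reactants: 9 (S)-lavandulyl iodide; 7 (4R)-8-bromo-5,7-dimethoxy-6-propanoyl-4-propyl-3,4-dihydro-2H-chromen-2-one
Product: 11 (4R)-5,7-dimethoxy-8-[(2R)-5-methyl-2-(prop-1-en-2-yl)hex-4-en-1-yl]-6-propanoyl-4-propyl-3,4-dihydro-2H-chromen-2-one, via lavandulylzinc iodide 10 (not isolated)
Conditions: 9, Zn dust, LiCl, THF, 40 °C; then 7, Pd(OAc)2 (3 mol %), SPhos (6 mol %), THF, rt → 50 °C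
Reagents that add atoms: none
Why: Negishi coupling: zinc insertion gives a primary alkylzinc iodide that tolerates ketone and lactone, and Pd(OAc)2/SPhos is established for joining primary alkylzinc halides to di-ortho-substituted aryl bromides without β-hydride loss, the stereocentre β to zinc being configurationally unaffected.

**Step 7**
Reactants: 11 the lavandulylated lactone
Product: 12 2-(trimethylsilyl)ethyl (3R)-3-{2-hydroxy-4,6-dimethoxy-3-[(2R)-5-methyl-2-(prop-1-en-2-yl)hex-4-en-1-yl]-5-propanoylphenyl}hexanoate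
Conditions: Me3SiCH2CH2OH, NaH, THF, 0 °C; then AcOH (1 equiv), 0 °C
Reagents that add atoms: 2-(trimethylsilyl)ethanol, C[Si](C)(C)CCO
Why: Alkoxide transesterification of the aryl lactone (an activated ester) is driven by release of the phenoxide and installs an ester that fluoride removes at the end, while the mild quench and prompt use should keep the hindered phenol ester from relactonising.

**Step 8**
Reactants: 13 3-methylbut-2-en-1-ol (prenol)
Product: 14 methyl 3-methylbut-2-en-1-yl carbonate
Conditions: ClCO2Me, pyridine, CH2Cl2, 0 °C → rt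
Reagents that add atoms: methyl chloroformate, COC(=O)Cl
Why: Chloroformate acylation of a primary allylic alcohol gives the allylic carbonate that ionises cleanly with zerovalent palladium.

**Step 9**
Reactants: 12 the phenol ester; 14 methyl 3-methylbut-2-en-1-yl carbonate
Product: 15 2-(trimethylsilyl)ethyl (3R)-3-{(5R)-2,4-dimethoxy-5-[(2R)-5-methyl-2-(prop-1-en-2-yl)hex-4-en-1-yl]-5-(3-methylbut-2-en-1-yl)-6-oxo-3-propanoylcyclohexa-1,3-dien-1-yl}hexanoate (C8 quaternary, C7 ketone in target numbering)
Conditions: Pd2(dba)3·CHCl3 (2.5 mol %), (R,R)-DACH-phenyl Trost ligand (7.5 mol %), 1,4-dioxane, rt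
Reagents that add atoms: none
Why: Palladium-catalysed asymmetric allylic alkylative dearomatisation (Tsuji–Trost type, as known for 2-naphthols and acylphloroglucinols): decarboxylative ionisation gives a π-prenyl palladium cation and methoxide, which deprotonates the phenol; O-prenylation is reversible under zerovalent palladium whereas attack of the less hindered ortho carbon C8 on the CH2 terminus is not, the chiral pocket of the Trost ligand (hand chosen for 8R) selects the ring face, and the two methyl ethers lock the product as the C7 ketone with C5=C6 and C4a=C8a.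

**Step 10**
Reactants: 15 the dienone
Product: 17 2-(trimethylsilyl)ethyl (3R)-3-{(5R)-2,4-dimethoxy-5-[(2R)-5-methyl-2-(prop-1-en-2-yl)hex-4-en-1-yl]-5-(3-methylbut-2-en-1-yl)-6-oxo-3-[(1Z)-1-(triethylsilyloxy)prop-1-en-1-yl]cyclohexa-1,3-dien-1-yl}hexanoate, via potassium Z-enolate 16 (not isolated)
Conditions: KHMDS, THF, −78 °C; TESOTf, −78 °C; Et3N-buffered work-up
Reagents that add atoms: triethylsilyl trifluoromethanesulfonate, CC[Si](CC)(CC)OS(=O)(=O)C(F)(F)F
Why: Kinetic enolisation of the ethyl ketone, whose bulky fully substituted vinyl residue forces the Z enolate as with ethyl mesityl ketone, followed by O-silylation (silyl enol ether formation) should give the Z enol ether in which C3–H, not the methyl, lies inside the future s-cis diene, the ester α-protons being less acidic and C7 having no α-hydrogen.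

**Step 11**
Reactants: 17 the Z silyl dienol ether; 18 acetaldehyde
Product: 20 2-(trimethylsilyl)ethyl (3R)-3-{(2R,3S,8R)-5-methoxy-2,3-dimethyl-8-[(2R)-5-methyl-2-(prop-1-en-2-yl)hex-4-en-1-yl]-8-(3-methylbut-2-en-1-yl)-4,7-dioxo-3,4,7,8-tetrahydro-2H-chromen-6-yl}hexanoate, via ketal cycloadduct 19 (not isolated)
Conditions: 18 (excess), CrCl(L) (10 mol %; L = dianion of 2-(adamantan-1-yl)-6-({[(1S,2R)-2-hydroxy-2,3-dihydro-1H-inden-1-yl]imino}methyl)-4-methylphenol), 4 Å MS, TBME, 0 °C → rt, sealed; then TFA (cat.), wet CH2Cl2, 0 °C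
Reagents that add atoms: none
Why: Proposed new method: the trivalent chromium complex CrCl(L) binds acetaldehyde anti to its methyl group and the aldehyde adds across C3 and C8a of the diene C8a(OMe)=C4a–C4(OSiEt3)=C3H–CH3 in a concerted but asynchronous [4+2] (C2–C3 ahead of O1–C8a), after which catalytic acid expels methanol from the ketal carbon C8a and the silyl group from O4 and restores C8a=C4a. The closest known reactions are the chromium Schiff-base-catalysed hetero-Diels–Alder additions of aldehydes to 1-methoxy-3-silyloxy-4-methyl dienes and to Brassard-type dienes with a doubly substituted alkoxy terminus; new is that the diene is part of a cyclohexadienone ring and is flanked on both sides. Ring B closes as a six-membered ring by cycloaddition, and even if the second bond lags, the cationic charge of the intermediate is spread over C4 and C8a only, so O1 closes on C8a (6-endo) and cannot reach C5. C2 (R) is set by the catalyst, which must present the Si face of acetaldehyde to C3, and C3 (S) follows from the Z enol ether (methyl outside) and the endo approach, which together give the cis-2,3-dimethyl pair. The diene face used is the one syn to the lavandulyl CH2 on C8; both C8 substituents are methylene groups, so substrate bias should be small and the catalyst hand decides (the mirror-image complex is used if induction proves opposite). The step needs cycloaddition over an open-chain Mukaiyama aldol path, which the weakly Lewis acidic, non-silylating chromium catalyst and the non-basic work-up are chosen to secure.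

**Step 12**
Reactants: 20 the C5 methyl enol ether
Product: 21 2-(trimethylsilyl)ethyl (3R)-3-{(2R,3S,8R)-5-hydroxy-2,3-dimethyl-8-[(2R)-5-methyl-2-(prop-1-en-2-yl)hex-4-en-1-yl]-8-(3-methylbut-2-en-1-yl)-4,7-dioxo-3,4,7,8-tetrahydro-2H-chromen-6-yl}hexanoate
Conditions: LiCl, DMSO, 100 °C; dil. aq. HCl work-up (0 °C)
Reagents that add atoms: none
Why: SN2 O-demethylation of a vinylogous methyl ester by chloride in DMSO, the method used for methyl enol ethers of dearomatised acylphloroglucinols, releases the stabilised triketone enolate, which then shields C3–H, in a non-basic medium that should leave the cis C2/C3 pair, the alkenes and the silylethyl ester untouched.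

**Step 13**
Reactants: 21 the silylethyl ester
Product: 22 (3R)-3-{(2R,3S,8R)-5-hydroxy-2,3-dimethyl-8-[(2R)-5-methyl-2-(prop-1-en-2-yl)hex-4-en-1-yl]-8-(3-methylbut-2-en-1-yl)-4,7-dioxo-3,4,7,8-tetrahydro-2H-chromen-6-yl}hexanoic acid (CNP0266113.2)
Conditions: TBAF, THF, 0 °C → rt; dil. aq. HCl work-up (0 °C)
Reagents that add atoms: none
Why: Fluoride-induced fragmentation of the 2-(trimethylsilyl)ethyl ester (β-elimination to ethene and Me3SiF) frees the acid without any acid treatment of the prenyl and isopropenyl groups, the acidic enol being deprotonated first so that C3 should not epimerise.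

**Compound list**

1 | 3,5-dimethoxyphenol | COc1cc(O)cc(OC)c1 | starting material
2 | ethyl 3-oxohexanoate | CCCC(=O)CC(=O)OCC | starting material
3 | 5,7-dimethoxy-4-propyl-2H-chromen-2-one | CCCC1=CC(=O)Oc2cc(OC)cc(OC)c12 | intermediate
4 | (4R)-5,7-dimethoxy-4-propyl-3,4-dihydro-2H-chromen-2-one | CCC[C@@H]1CC(=O)Oc2cc(OC)cc(OC)c21 | intermediate
5 | (4R)-8-bromo-5,7-dimethoxy-4-propyl-3,4-dihydro-2H-chromen-2-one | CCC[C@@H]1CC(=O)Oc2c(Br)c(OC)cc(OC)c21 | intermediate
6 | propanoyl chloride | CCC(=O)Cl | starting material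
7 | (4R)-8-bromo-5,7-dimethoxy-6-propanoyl-4-propyl-3,4-dihydro-2H-chromen-2-one | CCC[C@@H]1CC(=O)Oc2c(Br)c(OC)c(C(=O)CC)c(OC)c21 | intermediate
8 | (S)-lavandulol, (2S)-5-methyl-2-(prop-1-en-2-yl)hex-4-en-1-ol | C=C(C)[C@H](CC=C(C)C)CO | starting material
9 | (S)-lavandulyl iodide, (3S)-3-(iodomethyl)-2,6-dimethylhepta-1,5-diene | C=C(C)[C@H](CC=C(C)C)CI | intermediate
10 | [(2S)-5-methyl-2-(prop-1-en-2-yl)hex-4-en-1-yl]zinc iodide (not isolated) | C=C(C)[C@H](CC=C(C)C)C[Zn]I | intermediate
11 | (4R)-5,7-dimethoxy-8-[(2R)-5-methyl-2-(prop-1-en-2-yl)hex-4-en-1-yl]-6-propanoyl-4-propyl-3,4-dihydro-2H-chromen-2-one | C=C(C)[C@H](CC=C(C)C)Cc1c(OC)c(C(=O)CC)c(OC)c2c1OC(=O)C[C@H]2CCC | intermediate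
12 | 2-(trimethylsilyl)ethyl (3R)-3-{2-hydroxy-4,6-dimethoxy-3-[(2R)-5-methyl-2-(prop-1-en-2-yl)hex-4-en-1-yl]-5-propanoylphenyl}hexanoate | C=C(C)[C@H](CC=C(C)C)Cc1c(O)c([C@H](CCC)CC(=O)OCC[Si](C)(C)C)c(OC)c(C(=O)CC)c1OC | intermediate
13 | 3-methylbut-2-en-1-ol (prenol) | CC(C)=CCO | starting material
14 | methyl 3-methylbut-2-en-1-yl carbonate | COC(=O)OCC=C(C)C | intermediate
15 | 2-(trimethylsilyl)ethyl (3R)-3-{(5R)-2,4-dimethoxy-5-[(2R)-5-methyl-2-(prop-1-en-2-yl)hex-4-en-1-yl]-5-(3-methylbut-2-en-1-yl)-6-oxo-3-propanoylcyclohexa-1,3-dien-1-yl}hexanoate | C=C(C)[C@H](CC=C(C)C)C[C@@]1(CC=C(C)C)C(=O)C([C@H](CCC)CC(=O)OCC[Si](C)(C)C)=C(OC)C(C(=O)CC)=C1OC | intermediate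
16 | potassium (Z)-enolate of 15 at the propanoyl group (not isolated) | C=C(C)[C@H](CC=C(C)C)C[C@@]1(CC=C(C)C)C(=O)C([C@H](CCC)CC(=O)OCC[Si](C)(C)C)=C(OC)C(/C([O-])=C/C)=C1OC.[K+] | intermediate
17 | (Z)-triethylsilyl dienol ether of 15: 3-[(1Z)-1-(triethylsilyloxy)prop-1-en-1-yl] in place of 3-propanoyl | C=C(C)[C@H](CC=C(C)C)C[C@@]1(CC=C(C)C)C(=O)C([C@H](CCC)CC(=O)OCC[Si](C)(C)C)=C(OC)C(/C(O[Si](CC)(CC)CC)=C/C)=C1OC | intermediate
18 | acetaldehyde | CC=O | starting material
19 | [4+2] adduct: (2R,3S,8aR)-5,8a-dimethoxy-2,3-dimethyl-4-(triethylsilyloxy)-8,8a-dihydro-2H-chromen-7(3H)-one core, C8 substituents and C6 side chain as in 17, C8 unchanged in space (not isolated) | C=C(C)[C@H](CC=C(C)C)C[C@@]1(CC=C(C)C)C(=O)C([C@H](CCC)CC(=O)OCC[Si](C)(C)C)=C(OC)C2=C(O[Si](CC)(CC)CC)[C@@H](C)[C@@H](C)O[C@]21OC | intermediate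
20 | 2-(trimethylsilyl)ethyl (3R)-3-{(2R,3S,8R)-5-methoxy-2,3-dimethyl-8-[(2R)-5-methyl-2-(prop-1-en-2-yl)hex-4-en-1-yl]-8-(3-methylbut-2-en-1-yl)-4,7-dioxo-3,4,7,8-tetrahydro-2H-chromen-6-yl}hexanoate | C=C(C)[C@H](CC=C(C)C)C[C@@]1(CC=C(C)C)C(=O)C([C@H](CCC)CC(=O)OCC[Si](C)(C)C)=C(OC)C2=C1O[C@H](C)[C@H](C)C2=O | intermediate
21 | 2-(trimethylsilyl)ethyl (3R)-3-{(2R,3S,8R)-5-hydroxy-2,3-dimethyl-8-[(2R)-5-methyl-2-(prop-1-en-2-yl)hex-4-en-1-yl]-8-(3-methylbut-2-en-1-yl)-4,7-dioxo-3,4,7,8-tetrahydro-2H-chromen-6-yl}hexanoate | C=C(C)[C@H](CC=C(C)C)C[C@@]1(CC=C(C)C)C(=O)C([C@H](CCC)CC(=O)OCC[Si](C)(C)C)=C(O)C2=C1O[C@H](C)[C@H](C)C2=O | intermediate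
22 | (3R)-3-{(2R,3S,8R)-5-hydroxy-2,3-dimethyl-8-[(2R)-5-methyl-2-(prop-1-en-2-yl)hex-4-en-1-yl]-8-(3-methylbut-2-en-1-yl)-4,7-dioxo-3,4,7,8-tetrahydro-2H-chromen-6-yl}hexanoic acid | C=C(C)[C@H](CC=C(C)C)C[C@@]1(CC=C(C)C)C(=O)C([C@H](CCC)CC(=O)O)=C(O)C2=C1O[C@H](C)[C@H](C)C2=O | target

**Step count and risks**

Total steps: 13. Longest linear sequence: 11 steps (1, 2, 3, 4, 6, 7, 9, 10, 11, 12, 13) from 3,5-dimethoxyphenol; steps 5 and 8 prepare the two side-chain reagents.

Steps most likely to fail:

1. Step 11 (new method). The diene is flanked on both sides and twisted out of plane, and its alkoxy terminus C8a is fully substituted, so the cycloaddition may be slow. An open-chain Mukaiyama aldol path could then take over, with loss of cis selectivity and later ring closure at C5 as well as C8a. The catalyst may also fail to override the diene-face preference set by C8. Fallback with known chemistry, setting out from dienone 15: the propanoyl group is converted with diisopinocampheylboron triflate and iPr2NEt (CH2Cl2, −78 °C) into its Z enol borinate, and a Paterson-type syn aldol addition to acetaldehyde 18 (reagent hand chosen for Si-face attack) gives the syn aldol 2-(trimethylsilyl)ethyl (3R)-3-{(5R)-3-[(2S,3R)-3-hydroxy-2-methylbutanoyl]-2,4-dimethoxy-5-[(2R)-5-methyl-2-(prop-1-en-2-yl)hex-4-en-1-yl]-5-(3-methylbut-2-en-1-yl)-6-oxocyclohexa-1,3-dien-1-yl}hexanoate F1. PPTS in CH2Cl2 then closes ring B by conjugate addition of the hydroxyl to C8a and loss of methanol, which comes back to the route at 20. Here O1 is no longer delivered within a diene, so closure at C8a over C5 rests only on the direct conjugation of C8a with the C4 ketone, and any isomeric ring closure would have to be separated.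

2. Step 9. Facial selectivity at C8 may be poor on a fully substituted monocyclic phenol, and prenylation at O7 or at the more hindered C6 may compete. Fallback, setting out from phenol 12: the sodium phenoxide (NaH, toluene) is C-alkylated with prenyl bromide in the non-polar medium (alkylative dearomatisation of the lupulone type) without catalyst control. This gives 15 together with its C8 epimer, 2-(trimethylsilyl)ethyl (3R)-3-{(5S)-2,4-dimethoxy-5-[(2R)-5-methyl-2-(prop-1-en-2-yl)hex-4-en-1-yl]-5-(3-methylbut-2-en-1-yl)-6-oxo-3-propanoylcyclohexa-1,3-dien-1-yl}hexanoate F2. The two are diastereomers because of the two existing stereocentres and are separated by chromatography, and the route is rejoined at 15.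

3. Step 12. At the temperature needed for chloride attack, C3 may epimerise to the trans-dimethyl series, or the C8 prenyl group may shift thermally (retro-Claisen-type). Fallback, setting out from 20: the vinylogous methyl ester is hydrolysed instead by addition of water at C5 and loss of methanol in dilute HCl/THF at room temperature, which cleaves the C5–O bond rather than the O–CH3 bond and needs no heating. It makes no new compound and comes back to the route at 21.

**Further compounds**

F1 | step 11 | 2-(trimethylsilyl)ethyl (3R)-3-{(5R)-3-[(2S,3R)-3-hydroxy-2-methylbutanoyl]-2,4-dimethoxy-5-[(2R)-5-methyl-2-(prop-1-en-2-yl)hex-4-en-1-yl]-5-(3-methylbut-2-en-1-yl)-6-oxocyclohexa-1,3-dien-1-yl}hexanoate | C=C(C)[C@H](CC=C(C)C)C[C@@]1(CC=C(C)C)C(=O)C([C@H](CCC)CC(=O)OCC[Si](C)(C)C)=C(OC)C(C(=O)[C@@H](C)[C@@H](C)O)=C1OC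
F2 | step 9 | 2-(trimethylsilyl)ethyl (3R)-3-{(5S)-2,4-dimethoxy-5-[(2R)-5-methyl-2-(prop-1-en-2-yl)hex-4-en-1-yl]-5-(3-methylbut-2-en-1-yl)-6-oxo-3-propanoylcyclohexa-1,3-dien-1-yl}hexanoate (C8 epimer of 15) | C=C(C)[C@H](CC=C(C)C)C[C@]1(CC=C(C)C)C(=O)C([C@H](CCC)CC(=O)OCC[Si](C)(C)C)=C(OC)C(C(=O)CC)=C1OC
F0 | step 12 | none | none
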